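**Plan**

- Retrosynthesis: the C5 and C8 phenols are unmasked last from methyl ethers, and the quinone comes from a 4-methoxy-1-naphthol. Ring A (C1, C2, C3, C4, C4a, C8a) is para-dioxygenated at C1/C4 and carries its only substituent at C2, next to C1–O. It is therefore cut at C3–C4, C1–C2 and C1–C8a.
- These cuts give three pieces: an aryl(methoxy)carbene complex of zerovalent chromium (ring B, C4a, C8a and C4), one CO ligand (C1), and a terminal alkyne (C2, C3 and the whole side chain).
- Forward: the side chain is built as an alkyne (Weinreb amide, silyl ynone, carbinol, butanoate). Ring B is bought as 2-bromo-1,4-dimethoxybenzene and converted into the carbene complex. Ring A is then closed by Dötz benzannulation and oxidised to the quinone, and ring B is demethylated oxidatively.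
- Stereochemistry: the single (R)-centre comes from Noyori transfer hydrogenation of the ynone with the (R,R)-TsDPEN ruthenium catalyst. It is esterified before the benzannulation and is not involved in any later bond change.

Key step: step 7

Assumption: "butylshikonin" is read as the O-butanoyl (butyryl) ester of (R)-shikonin, as the SMILES shows; the naphthazarin tautomer drawn stands for the rapidly equilibrating pair.

Conventions: ring atoms carry naphthalene locants; ring A is C1, C2, C3, C4, C4a, C8a and ring B is C4a, C5, C6, C7, C8, C8a. In the SMILES strings, CO ligands on chromium are written Cr=C=O, and hapto-bound complexes are written as ligand and Cr(CO)3 unit joined by a dot.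

**Route**

Step 1
Reactants: 1 4-methylpent-3-enoic acid
Product: 3 N-methoxy-N,4-dimethylpent-3-enamide, via acyl imidazole 2 (not isolated)
Conditions: CDI (1.1 equiv), CH2Cl2, 0 °C → rt; then MeNHOMe·HCl (1.2 equiv), rt
Reagents that add atoms: N,O-dimethylhydroxylamine hydrochloride, CNOC.Cl
Why: Carboxyl activation as the acyl imidazole followed by aminolysis (Weinreb amide formation) runs near neutrality, so the β,γ-double bond should not move into conjugation.

Step 2
Reactants: 3 N-methoxy-N,4-dimethylpent-3-enamide; 4 ethynyltrimethylsilane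
Product: 7 6-methyl-1-(trimethylsilyl)hept-5-en-1-yn-3-one, via lithium (trimethylsilyl)acetylide 5 (not isolated), via tetrahedral lithium alkoxide 6 (not isolated)
Conditions: 4, n-BuLi, THF, −78 °C; then 3, −78 → −20 °C; cold aq. NH4Cl
Reagents that add atoms: none
Why: Weinreb ketone synthesis: acetylide 5 adds only once because the chelated alkoxide 6 persists until the cold aqueous quench, which releases ynone 7 before the doubly activated CH2 group can isomerise.

Step 3
Reactants: 7 6-methyl-1-(trimethylsilyl)hept-5-en-1-yn-3-one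
Product: 8 (R)-6-methyl-1-(trimethylsilyl)hept-5-en-1-yn-3-ol
Conditions: Ru[(R,R)-TsNCHPhCHPhNH](p-cymene) (1 mol%), 2-propanol, rt
Reagents that add atoms: none
Why: Noyori asymmetric transfer hydrogenation of an acetylenic ketone: hydride on ruthenium and the N–H proton are delivered together through a six-membered transition state in which the alkynyl group takes the place an aryl group has in aryl ketones, so the (R,R)-diamine catalyst is expected to give the (R)-carbinol, and the base-free medium should leave the skipped alkene in place.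

Step 4
Reactants: 8 (R)-6-methyl-1-(trimethylsilyl)hept-5-en-1-yn-3-ol
Product: 9 (R)-6-methylhept-5-en-1-yn-3-ol
Conditions: K2CO3 (0.3 equiv), MeOH, 0 °C → rt
Reagents that add atoms: none
Why: Methoxide-mediated protodesilylation of the alkynyl–silicon bond is fast and does not touch the carbinol centre or the alkene; the volatile product should be concentrated cold or carried on in solution.

Step 5
Reactants: 9 (R)-6-methylhept-5-en-1-yn-3-ol
Product: 10 (R)-6-methylhept-5-en-1-yn-3-yl butanoate
Conditions: (n-PrCO)2O, Et3N, DMAP (cat.), CH2Cl2, 0 °C → rt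
Reagents that add atoms: butyric anhydride, CCCC(=O)OC(=O)CCC
Why: DMAP-catalysed acylation occurs at oxygen with retention at carbon, so the ester of the target is in place before the sensitive benzylic position exists.

Step 6
Reactants: 11 2-bromo-1,4-dimethoxybenzene; 12 chromium hexacarbonyl Cr(CO)6
Product: 15 pentacarbonyl[(2,5-dimethoxyphenyl)(methoxy)methylidene]chromium, via (2,5-dimethoxyphenyl)lithium 13 (not isolated), via lithium acylchromate 14 (not isolated)
Conditions: n-BuLi, THF, −78 °C; Cr(CO)6, −78 °C → rt; then MeOTf, CH2Cl2, 0 °C → rt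
Reagents that add atoms: methyl trifluoromethanesulfonate (MeOTf), COS(=O)(=O)C(F)(F)F
Why: Fischer carbene synthesis: bromine–lithium exchange gives aryllithium 13, which adds to a CO ligand of Cr(CO)6 to form acylchromate 14, and the hard alkylating agent MeOTf methylates its oxygen.

Step 7
Reactants: 15 pentacarbonyl[(2,5-dimethoxyphenyl)(methoxy)methylidene]chromium; 10 (R)-6-methylhept-5-en-1-yn-3-yl butanoate
Product: 18 (R)-1-(1-hydroxy-4,5,8-trimethoxynaphthalen-2-yl)-4-methylpent-3-en-1-yl butanoate, via chromium-bound vinylketene 16 (not isolated), via tricarbonylchromium naphthol complex 17 (not isolated)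
Conditions: 15 (1 equiv), 10 (1.5 equiv), degassed THF (0.05 M), 50 °C, Ar; then air, Et2O, rt
Reagents that add atoms: none
Why: Loss of one CO from zerovalent chromium in 15, helped by transient chelation of the ortho methoxy group, frees a site for alkyne 10, which inserts into the Cr=C bond (C3–C4); migration of a CO ligand onto the new metal-bound carbon (C1–C2) then gives vinylketene complex 16. Ring A closes by 6π-electrocyclisation of 16 onto the only unsubstituted ortho carbon of the aryl group (C1–C8a), and a hydrogen shift aromatises the ring to naphthol complex 17, which air demetallates to 18. The closest known reaction type is the Dötz benzannulation of aryl(alkoxy)carbene chromium complexes with terminal alkynes, which covers 2,5-dimethoxyphenyl complexes and alkynes with propargylic oxygen substituents. No stereocentre is created: the (R)-centre lies outside the reacting atoms, and the planar chirality of 17 disappears on decomplexation. The selectivity needed is the regiochemistry of alkyne insertion, and it is secured sterically because a terminal alkyne places its CH next to the carbene carbon (C4) and its branched propargylic carbon next to the CO-derived C1. The prenyl alkene stands in a 1,5-relation to the alkyne and is trisubstituted, so interception of the metal carbene by cyclopropanation is not expected to compete.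

Step 8
Reactants: 18 (R)-1-(1-hydroxy-4,5,8-trimethoxynaphthalen-2-yl)-4-methylpent-3-en-1-yl butanoate
Product: 19 (R)-1-(5,8-dimethoxy-1,4-dioxo-1,4-dihydronaphthalen-2-yl)-4-methylpent-3-en-1-yl butanoate
Conditions: (NH4)2Ce(NO3)6 (2.2 equiv), MeCN/H2O 4:1, 0 °C
Reagents that add atoms: water, O
Why: Oxidative demethylation: the free C1 phenol with its para methoxy group makes ring A far easier to oxidise than the bis-ether ring B, so tetravalent cerium removes two electrons from ring A only, water adds at C4 and methanol leaves, and the resulting electron-poor dimethoxynaphthoquinone should resist further oxidation by this reagent.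

Step 9
Reactants: 19 (R)-1-(5,8-dimethoxy-1,4-dioxo-1,4-dihydronaphthalen-2-yl)-4-methylpent-3-en-1-yl butanoate
Product: 21 (R)-1-(5,8-dihydroxy-1,4-dioxo-1,4-dihydronaphthalen-2-yl)-4-methylpent-3-en-1-yl butanoate (butyrylshikonin), via naphthalene-1,4,5,8-tetrone 20 (not isolated)
Conditions: AgO (excess), 6 M HNO3, acetone, rt, minutes; then CHCl3, aq. Na2S2O4, rt, air
Reagents that add atoms: water, O
Why: Oxidative demethylation of the deactivated ring B needs the stronger oxidant AgO in nitric acid, a combination used for 2-(1-acyloxyalkyl)-5,8-dimethoxy-1,4-naphthoquinones, with water supplying the C5 and C8 oxygens; the dithionite wash then returns tetrone 20 to the naphthazarin oxidation level without touching ester, alkene or stereocentre.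

**Compound list**

1 | 4-methylpent-3-enoic acid | CC(C)=CCC(=O)O | starting material
2 | 1-(1H-imidazol-1-yl)-4-methylpent-3-en-1-one (acyl imidazole) | CC(C)=CCC(=O)n1ccnc1 | intermediate
3 | N-methoxy-N,4-dimethylpent-3-enamide | CC(C)=CCC(=O)N(C)OC | intermediate
4 | ethynyltrimethylsilane | C#C[Si](C)(C)C | starting material
5 | lithium (trimethylsilyl)acetylide | [Li]C#C[Si](C)(C)C | intermediate
6 | lithium 3-[methoxy(methyl)amino]-6-methyl-1-(trimethylsilyl)hept-5-en-1-yn-3-olate (tetrahedral adduct, racemic at C3) | CON(C)C(O[Li])(CC=C(C)C)C#C[Si](C)(C)C | intermediate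
7 | 6-methyl-1-(trimethylsilyl)hept-5-en-1-yn-3-one | CC(C)=CCC(=O)C#C[Si](C)(C)C | intermediate
8 | (R)-6-methyl-1-(trimethylsilyl)hept-5-en-1-yn-3-ol | O[C@H](CC=C(C)C)C#C[Si](C)(C)C | intermediate
9 | (R)-6-methylhept-5-en-1-yn-3-ol | O[C@H](CC=C(C)C)C#C | intermediate
10 | (R)-6-methylhept-5-en-1-yn-3-yl butanoate | CCCC(=O)O[C@H](CC=C(C)C)C#C | intermediate
11 | 2-bromo-1,4-dimethoxybenzene | COc1ccc(OC)c(Br)c1 | starting material
12 | chromium hexacarbonyl Cr(CO)6 | O=C=[Cr](=C=O)(=C=O)(=C=O)(=C=O)=C=O | starting material
13 | (2,5-dimethoxyphenyl)lithium | [Li]c1cc(OC)ccc1OC | intermediate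
14 | lithium pentacarbonyl[(2,5-dimethoxyphenyl)(oxido)methylidene]chromate (acylchromate) | [Li+].[O-]C(=[Cr](=C=O)(=C=O)(=C=O)(=C=O)=C=O)c1cc(OC)ccc1OC | intermediate
15 | pentacarbonyl[(2,5-dimethoxyphenyl)(methoxy)methylidene]chromium | COC(=[Cr](=C=O)(=C=O)(=C=O)(=C=O)=C=O)c1cc(OC)ccc1OC | intermediate
16 | tricarbonylchromium complex (tetrahapto) of the vinylketene (R,E)-4-(2,5-dimethoxyphenyl)-4-methoxy-2-[1-(butanoyloxy)-4-methylpent-3-en-1-yl]buta-1,3-dien-1-one | CCCC(=O)O[C@H](CC=C(C)C)C(=C=O)/C=C(/OC)c1cc(OC)ccc1OC.O=C=[Cr](=C=O)=C=O | intermediate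
17 | tricarbonylchromium complex of naphthol 18, metal hexahapto-bound to ring A | CCCC(=O)O[C@H](CC=C(C)C)c1cc(OC)c2c(OC)ccc(OC)c2c1O.O=C=[Cr](=C=O)=C=O | intermediate
18 | (R)-1-(1-hydroxy-4,5,8-trimethoxynaphthalen-2-yl)-4-methylpent-3-en-1-yl butanoate | CCCC(=O)O[C@H](CC=C(C)C)c1cc(OC)c2c(OC)ccc(OC)c2c1O | intermediate
19 | (R)-1-(5,8-dimethoxy-1,4-dioxo-1,4-dihydronaphthalen-2-yl)-4-methylpent-3-en-1-yl butanoate | CCCC(=O)O[C@H](CC=C(C)C)C1=CC(=O)c2c(OC)ccc(OC)c2C1=O | intermediate
20 | (R)-4-methyl-1-(1,4,5,8-tetraoxo-1,4,5,8-tetrahydronaphthalen-2-yl)pent-3-en-1-yl butanoate | CCCC(=O)O[C@H](CC=C(C)C)C1=CC(=O)C2=C(C1=O)C(=O)C=CC2=O | intermediate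
21 | (R)-1-(5,8-dihydroxy-1,4-dioxo-1,4-dihydronaphthalen-2-yl)-4-methylpent-3-en-1-yl butanoate (butyrylshikonin) | CCCC(=O)O[C@H](CC=C(C)C)C1=CC(=O)c2c(O)ccc(O)c2C1=O | target

**Step count**

Total: 9 steps. Longest linear sequence: 8 steps (steps 1, 2, 3, 4, 5, 7, 8, 9); the carbene branch (step 6) joins at step 7.

**Steps most likely to fail**

1. Step 9. The trisubstituted alkene may be over-oxidised or nitrated and the ester may be lost in the strongly oxidising nitric acid medium, or the electron-poor ring B may be only partly oxidised. The fallback swaps which ring is oxidised, so that no oxidant stronger than (NH4)2Ce(NO3)6 is needed. It sets out from 19 and returns at 21. Quinone 19 is reductively acetylated (Zn dust, Ac2O, Et3N, DMAP, rt) to (R)-1-(1,4-diacetoxy-5,8-dimethoxynaphthalen-2-yl)-4-methylpent-3-en-1-yl butanoate F1. Ring A is now a deactivated bis-acetate, so (NH4)2Ce(NO3)6 in MeCN/H2O at 0 °C should demethylate ring B oxidatively and give (R)-1-(1,4-diacetoxy-5,8-dioxo-5,8-dihydronaphthalen-2-yl)-4-methylpent-3-en-1-yl butanoate F2. Selective cleavage of the two activated aryl acetates (NH4OAc, MeOH/H2O, rt) in the presence of the secondary alkyl butanoate should then give the naphthazarin, whose tautomers are 21.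

2. Step 7. The benzylic butanoate may ionise or eliminate from the electron-rich, chromium-bound naphthol (ortho-quinone methide pathway, with loss of the ester or of configuration), or the acyl group may move to the neighbouring phenol. The fallback carries the carbinol through the benzannulation as a silyl ether and acylates at the quinone stage. It sets out from 9 and returns at 19. Alcohol 9 is silylated (TBSCl, imidazole, DMF) to (R)-tert-butyldimethyl[(6-methylhept-5-en-1-yn-3-yl)oxy]silane F3. Benzannulation of 15 with F3 under the conditions of step 7 should pass through the vinylketene complex F4 and the tricarbonylchromium naphthol complex F5 to (R)-2-{1-[(tert-butyldimethylsilyl)oxy]-4-methylpent-3-en-1-yl}-4,5,8-trimethoxynaphthalen-1-ol F6. (NH4)2Ce(NO3)6 then gives (R)-2-{1-[(tert-butyldimethylsilyl)oxy]-4-methylpent-3-en-1-yl}-5,8-dimethoxynaphthalene-1,4-dione F7, and HF·pyridine in THF at 0 °C frees (R)-2-(1-hydroxy-4-methylpent-3-en-1-yl)-5,8-dimethoxynaphthalene-1,4-dione F8. Butyric anhydride with Et3N and DMAP converts F8 to 19.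

3. Step 3. Facial selectivity of hydride transfer may be insufficient, or the β,γ-double bond may drift into conjugation before reduction. The fallback replaces asymmetric reduction by kinetic resolution. It sets out from 7 and returns at 9. Luche reduction (NaBH4, CeCl3·7H2O, MeOH, −78 °C) gives racemic 6-methyl-1-(trimethylsilyl)hept-5-en-1-yn-3-ol F9, and K2CO3 in MeOH gives racemic 6-methylhept-5-en-1-yn-3-ol F10. Candida antarctica lipase B with vinyl butanoate in hexane is expected, by the empirical size rule for secondary alcohols with ethynyl as the smaller group, to acylate the (S)-alcohol to (S)-6-methylhept-5-en-1-yn-3-yl butanoate F11 and leave (R)-alcohol 9, which is separated by chromatography. The same enzymatic acylation could also be used to raise the enantiomeric purity of 9 obtained from step 3.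

**Further compounds**

F1 | step 9 | (R)-1-(1,4-diacetoxy-5,8-dimethoxynaphthalen-2-yl)-4-methylpent-3-en-1-yl butanoate | CCCC(=O)O[C@H](CC=C(C)C)c1cc(OC(C)=O)c2c(OC)ccc(OC)c2c1OC(C)=O
F2 | step 9 | (R)-1-(1,4-diacetoxy-5,8-dioxo-5,8-dihydronaphthalen-2-yl)-4-methylpent-3-en-1-yl butanoate | CCCC(=O)O[C@H](CC=C(C)C)c1cc(OC(C)=O)c2C(=O)C=CC(=O)c2c1OC(C)=O
F3 | step 7 | (R)-tert-butyldimethyl[(6-methylhept-5-en-1-yn-3-yl)oxy]silane | CC(C)(C)[Si](C)(C)O[C@H](CC=C(C)C)C#C
F4 | step 7 | tricarbonylchromium complex (tetrahapto) of the vinylketene (R,E)-2-{1-[(tert-butyldimethylsilyl)oxy]-4-methylpent-3-en-1-yl}-4-(2,5-dimethoxyphenyl)-4-methoxybuta-1,3-dien-1-one | CC(C)(C)[Si](C)(C)O[C@H](CC=C(C)C)C(=C=O)/C=C(/OC)c1cc(OC)ccc1OC.O=C=[Cr](=C=O)=C=O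
F5 | step 7 | tricarbonylchromium complex of naphthol F6, metal hexahapto-bound to ring A | CC(C)(C)[Si](C)(C)O[C@H](CC=C(C)C)c1cc(OC)c2c(OC)ccc(OC)c2c1O.O=C=[Cr](=C=O)=C=O
F6 | step 7 | (R)-2-{1-[(tert-butyldimethylsilyl)oxy]-4-methylpent-3-en-1-yl}-4,5,8-trimethoxynaphthalen-1-ol | CC(C)(C)[Si](C)(C)O[C@H](CC=C(C)C)c1cc(OC)c2c(OC)ccc(OC)c2c1O
F7 | step 7 | (R)-2-{1-[(tert-butyldimethylsilyl)oxy]-4-methylpent-3-en-1-yl}-5,8-dimethoxynaphthalene-1,4-dione | CC(C)(C)[Si](C)(C)O[C@H](CC=C(C)C)C1=CC(=O)c2c(OC)ccc(OC)c2C1=O
F8 | step 7 | (R)-2-(1-hydroxy-4-methylpent-3-en-1-yl)-5,8-dimethoxynaphthalene-1,4-dione | O[C@H](CC=C(C)C)C1=CC(=O)c2c(OC)ccc(OC)c2C1=O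
F9 | step 3 | racemic 6-methyl-1-(trimethylsilyl)hept-5-en-1-yn-3-ol | OC(CC=C(C)C)C#C[Si](C)(C)C
F10 | step 3 | racemic 6-methylhept-5-en-1-yn-3-ol | OC(CC=C(C)C)C#C
F11 | step 3 | (S)-6-methylhept-5-en-1-yn-3-yl butanoate | CCCC(=O)O[C@@H](CC=C(C)C)C#C
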